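**Retrosynthetic overview**
1. C1–O2 (2,5-dihydrofuran, last ring): 5-exo oxa-Michael addition of the C3 hydroxyl onto a dienone arm on C7a, released by silylene cleavage; this sets C1.
2. Enol ester: O-acylation of the C7 acetaldehyde enolate with 3-methylbut-2-enoyl chloride.
3. Key step, C6–C7 (cyclohexene ring): iron-hydride hydrogen-atom transfer gives a tertiary C6 radical that closes 6-exo onto an enal arm; C6 and C7 are set from C4.
4. Acyclic precursor: 3,4-dibromofuran-2(5H)-one supplies C1, C7a, C3a and C3 with fixed alkene geometry. Asymmetric Ni/Cr coupling at the β-bromide sets C4, a lactol Wittig reaction gives the enone arm, and a Heck reaction with acrolein at the α-bromide gives the enal arm.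
5. Ring order: dioxasilinane (protecting ring and conformational lock) → cyclohexene (radical) → dihydrofuran (oxa-Michael).

Assumption: 3,4-dibromofuran-2(5H)-one is taken as a catalogue compound. Target atoms are numbered as in 2-benzofuran (C1 bears the 2-oxopropyl group, O2, C3, C3a, C4 bears OH, C5, C6 quaternary, C7 bears the enol ester, C7a).

**Step 1**
Reactants: 1 3-methylbut-3-en-1-ol; 2 1-bromo-3-methylbut-2-ene
Product: 4 7-methyl-3-methylideneoct-6-en-1-ol, via dilithio dianion 3 (not isolated)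
Conditions: n-BuLi (2.2 equiv), TMEDA, Et2O/hexane, 0 °C to rt; then 2, −78 °C to rt
Reagents that add atoms: none
Why: Alkoxide-assisted allylic lithiation of the methyl group gives a symmetric 2-substituted allyl dianion that is C-alkylated at the primary carbon of prenyl bromide (SN2 allyl–allyl coupling), and no stereocenter is formed.

**Step 2**
Reactants: 4 7-methyl-3-methylideneoct-6-en-1-ol
Product: 5 7-methyl-3-methylideneoct-6-enal
Conditions: PhI(OAc)2, TEMPO (10 mol %), CH2Cl2, rt; used crude at once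
Reagents that add atoms: none
Why: The TEMPO/oxoammonium oxidation stops at the aldehyde and runs without strong acid or base, so the β,γ-unsaturated aldehyde is not isomerised into conjugation.

**Step 3**
Reactants: 5 7-methyl-3-methylideneoct-6-enal; 6 3,4-dibromofuran-2(5H)-one
Product: 7 3-bromo-4-[(1R)-1-hydroxy-7-methyl-3-methylideneoct-6-en-1-yl]furan-2(5H)-one
Conditions: CrCl2 (15 mol %), NiCl2 (2 mol %), Kishi-type chiral sulfonamide–oxazoline ligand (17 mol %), Et3N, Mn, Zr(C5H5)2Cl2, LiCl, MeCN, rt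
Reagents that add atoms: none
Why: In this catalytic asymmetric Nozaki–Hiyama–Kishi coupling, zerovalent nickel inserts into the more activated C4 (β) C–Br bond of 6, and the derived vinylchromium species adds to the aldehyde inside the chiral chromium–sulfonamide complex, with the ligand enantiomer chosen to give the R carbinol (target C4); the α-bromide, the lactone and both alkenes are left untouched.

**Step 4**
Reactants: 7 3-bromo-4-[(1R)-1-hydroxy-7-methyl-3-methylideneoct-6-en-1-yl]furan-2(5H)-one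
Product: 8 3-bromo-4-[(1R)-1-hydroxy-7-methyl-3-methylideneoct-6-en-1-yl]-2,5-dihydrofuran-2-ol (anomer mixture)
Conditions: i-Bu2AlH (2.3 equiv), CH2Cl2, −78 °C; aq. potassium sodium tartrate
Reagents that add atoms: none
Why: Low-temperature DIBAL reduction of the γ-lactone stops at the lactol because the aluminium hemiacetal is stable at −78 °C (one equivalent is consumed by the free hydroxyl), and the neutral work-up avoids acid-induced dehydration to a furan; the anomeric centre is lost in the next step.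

**Step 5**
Reactants: 8 3-bromo-4-[(1R)-1-hydroxy-7-methyl-3-methylideneoct-6-en-1-yl]-2,5-dihydrofuran-2-ol
Product: 9 (3E,5Z,7R)-5-bromo-7-hydroxy-6-(hydroxymethyl)-13-methyl-9-methylidenetetradeca-3,5,12-trien-2-one
Conditions: Ph3P=CHC(O)CH3 (1.2 equiv), CH2Cl2, rt; carried on without delay
Reagents that add atoms: 1-(triphenyl-λ5-phosphanylidene)propan-2-one, CC(=O)C=P(c1ccccc1)(c1ccccc1)c1ccccc1
Why: Wittig olefination of the open hydroxy-enal tautomer with a stabilised ylide gives the E enone and keeps the ring-derived Z geometry of the tetrasubstituted alkene (enone arm cis to CH2OH, bromine cis to C4); under neutral conditions the hydroxy dienone has not yet closed by oxa-Michael addition.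

**Step 6**
Reactants: 9 (3E,5Z,7R)-5-bromo-7-hydroxy-6-(hydroxymethyl)-13-methyl-9-methylidenetetradeca-3,5,12-trien-2-one
Product: 10 (3E,5Z)-5-bromo-5-[(4R)-2,2-di-tert-butyl-4-(6-methyl-2-methylidenehept-5-en-1-yl)-1,3,2-dioxasilinan-5-ylidene]pent-3-en-2-one
Conditions: t-Bu2Si(OTf)2, 2,6-lutidine, CH2Cl2, −40 to 0 °C
Reagents that add atoms: di-tert-butylsilyl bis(trifluoromethanesulfonate), CC(C)(C)[Si](OS(=O)(=O)C(F)(F)F)(OS(=O)(=O)C(F)(F)F)C(C)(C)C
Why: Silylene formation on the 1,3-diol (six-membered dioxasilinane) masks both hydroxyls against Michael addition and holds the C4–O bond in the plane of the tetrasubstituted alkene with the C5 chain perpendicular to it, which is the conformational lock used in step 8.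

**Step 7**
Reactants: 10 (3E,5Z)-5-bromo-5-[(4R)-2,2-di-tert-butyl-4-(6-methyl-2-methylidenehept-5-en-1-yl)-1,3,2-dioxasilinan-5-ylidene]pent-3-en-2-one; 11 prop-2-enal (acrolein)
Product: 12 (2E,5E)-4-[(4R)-2,2-di-tert-butyl-4-(6-methyl-2-methylidenehept-5-en-1-yl)-1,3,2-dioxasilinan-5-ylidene]-7-oxoocta-2,5-dienal (enal arm cis to ring C4)
Conditions: Pd(OAc)2 (5 mol %), n-Bu4NCl, NaHCO3, DMF, 45 °C
Reagents that add atoms: none
Why: Mizoroki–Heck coupling of the 2-bromo-1,3-diene with acrolein under ligand-free phase-transfer (Jeffery) conditions gives the E enal by syn insertion and β-hydride elimination, with retention at the bromine-bearing carbon, so the enal arm sits cis to C4.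

**Step 8**
Reactants: 12 (2E,5E)-4-[(4R)-2,2-di-tert-butyl-4-(6-methyl-2-methylidenehept-5-en-1-yl)-1,3,2-dioxasilinan-5-ylidene]-7-oxoocta-2,5-dienal
Product: 13 2-[(6R,7S,8aR)-2,2-di-tert-butyl-7-methyl-7-(4-methylpent-3-en-1-yl)-5-[(1E)-3-oxobut-1-en-1-yl]-6,7,8,8a-tetrahydro-4H-1,3,2-benzodioxasilin-6-yl]acetaldehyde
Conditions: Fe(acac)3 (30 mol %), PhSiH3 (2.5 equiv), EtOH/ethylene glycol 5:1, 0.01 M, 60 °C
Reagents that add atoms: none
Why: In this metal-hydride hydrogen-atom-transfer reductive olefin coupling, the iron hydride delivers H• to the less hindered 1,1-disubstituted alkene (creating the C6 methyl and a tertiary C6 radical), which closes 6-exo-trig onto C7 of the cis enal arm (the trans enone arm is out of reach) before the α-formyl radical is reduced and protonated; in the chair-like transition state the silylene keeps C4–O pseudo-equatorial, the enal arm stays pseudo-equatorial and the larger homoprenyl group takes the pseudo-equatorial site on the radical carbon with methyl pseudo-axial, giving the 6S,7R arrangement of the target (its C6 and C7) as the major diastereomer, isolated by chromatography.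

**Step 9**
Reactants: 13 2-[(6R,7S,8aR)-2,2-di-tert-butyl-7-methyl-7-(4-methylpent-3-en-1-yl)-5-[(1E)-3-oxobut-1-en-1-yl]-6,7,8,8a-tetrahydro-4H-1,3,2-benzodioxasilin-6-yl]acetaldehyde; 14 3-methylbut-2-enoyl chloride
Product: 16 (E)-2-[(6R,7S,8aR)-2,2-di-tert-butyl-7-methyl-7-(4-methylpent-3-en-1-yl)-5-[(1E)-3-oxobut-1-en-1-yl]-6,7,8,8a-tetrahydro-4H-1,3,2-benzodioxasilin-6-yl]ethenyl 3-methylbut-2-enoate, via potassium enolate 15 (not isolated)
Conditions: KOt-Bu (1.05 equiv), THF, −78 °C; then 14, −78 °C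
Reagents that add atoms: none
Why: The aldehyde α-CH2 is the most acidic site (the methyl ketone is about three pKa units weaker), and its potassium enolate is O-acylated by the hard acyl chloride (enol ester formation); the E enolate is favoured because the bulky C7 substituent avoids the solvated O–K group, and the minor Z isomer is removed by chromatography.

**Step 10**
Reactants: 16 (E)-2-[(6R,7S,8aR)-2,2-di-tert-butyl-7-methyl-7-(4-methylpent-3-en-1-yl)-5-[(1E)-3-oxobut-1-en-1-yl]-6,7,8,8a-tetrahydro-4H-1,3,2-benzodioxasilin-6-yl]ethenyl 3-methylbut-2-enoate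
Product: 18 neovibsanin I, via diol dienone 17 (not isolated)
Conditions: HF·pyridine, pyridine, THF, 0 °C to rt; then Et3N, DBU (20 mol %), rt
Reagents that add atoms: none
Why: Fluoride removes the silylene, and the freed C3 hydroxyl adds to the dienone in a reversible, base-catalysed 5-exo-trig oxa-Michael reaction (the C4 hydroxyl cannot reach C1 without forming a bridgehead alkene), so C1 is set under thermodynamic control with the 2-oxopropyl group trans to the neighbouring C7 side chain (1S); the enol ester survives buffered HF and brief amine base.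

**Compound list**
1 | 3-methylbut-3-en-1-ol | C=C(C)CCO | starting material
2 | 1-bromo-3-methylbut-2-ene (prenyl bromide) | CC(C)=CCBr | starting material
3 | dilithio dianion of 1 (lithium 3-(lithiomethyl)but-3-en-1-olate) | [Li]CC(=C)CCO[Li] | intermediate
4 | 7-methyl-3-methylideneoct-6-en-1-ol | C=C(CCO)CCC=C(C)C | intermediate
5 | 7-methyl-3-methylideneoct-6-enal | C=C(CC=O)CCC=C(C)C | intermediate
6 | 3,4-dibromofuran-2(5H)-one | O=C1OCC(Br)=C1Br | starting material
7 | 3-bromo-4-[(1R)-1-hydroxy-7-methyl-3-methylideneoct-6-en-1-yl]furan-2(5H)-one | O=C1OCC(=C1Br)[C@H](O)CC(=C)CCC=C(C)C | intermediate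
8 | 3-bromo-4-[(1R)-1-hydroxy-7-methyl-3-methylideneoct-6-en-1-yl]-2,5-dihydrofuran-2-ol (anomer mixture) | OC1OCC(=C1Br)[C@H](O)CC(=C)CCC=C(C)C | intermediate
9 | (3E,5Z,7R)-5-bromo-7-hydroxy-6-(hydroxymethyl)-13-methyl-9-methylidenetetradeca-3,5,12-trien-2-one | CC(=O)/C=C/C(Br)=C(\CO)[C@H](O)CC(=C)CCC=C(C)C | intermediate
10 | (3E,5Z)-5-bromo-5-[(4R)-2,2-di-tert-butyl-4-(6-methyl-2-methylidenehept-5-en-1-yl)-1,3,2-dioxasilinan-5-ylidene]pent-3-en-2-one | CC(=O)/C=C/C(Br)=C1\CO[Si](C(C)(C)C)(C(C)(C)C)O[C@@H]1CC(=C)CCC=C(C)C | intermediate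
11 | prop-2-enal (acrolein) | C=CC=O | starting material
12 | (2E,5E)-4-[(4R)-2,2-di-tert-butyl-4-(6-methyl-2-methylidenehept-5-en-1-yl)-1,3,2-dioxasilinan-5-ylidene]-7-oxoocta-2,5-dienal | CC(=O)/C=C/C(/C=C/C=O)=C1\CO[Si](C(C)(C)C)(C(C)(C)C)O[C@@H]1CC(=C)CCC=C(C)C | intermediate
13 | 2-[(6R,7S,8aR)-2,2-di-tert-butyl-7-methyl-7-(4-methylpent-3-en-1-yl)-5-[(1E)-3-oxobut-1-en-1-yl]-6,7,8,8a-tetrahydro-4H-1,3,2-benzodioxasilin-6-yl]acetaldehyde | CC(=O)/C=C/C1=C2CO[Si](C(C)(C)C)(C(C)(C)C)O[C@@H]2C[C@](C)(CCC=C(C)C)[C@H]1CC=O | intermediate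
14 | 3-methylbut-2-enoyl chloride | CC(C)=CC(=O)Cl | starting material
15 | potassium (E)-enolate of 13 | CC(=O)/C=C/C1=C2CO[Si](C(C)(C)C)(C(C)(C)C)O[C@@H]2C[C@](C)(CCC=C(C)C)[C@H]1/C=C/[O-].[K+] | intermediate
16 | (E)-2-[(6R,7S,8aR)-2,2-di-tert-butyl-7-methyl-7-(4-methylpent-3-en-1-yl)-5-[(1E)-3-oxobut-1-en-1-yl]-6,7,8,8a-tetrahydro-4H-1,3,2-benzodioxasilin-6-yl]ethenyl 3-methylbut-2-enoate | CC(=O)/C=C/C1=C2CO[Si](C(C)(C)C)(C(C)(C)C)O[C@@H]2C[C@](C)(CCC=C(C)C)[C@H]1/C=C/OC(=O)C=C(C)C | intermediate
17 | (E)-2-[(1R,4R,6S)-4-hydroxy-3-(hydroxymethyl)-6-methyl-6-(4-methylpent-3-en-1-yl)-2-[(1E)-3-oxobut-1-en-1-yl]cyclohex-2-en-1-yl]ethenyl 3-methylbut-2-enoate | CC(=O)/C=C/C1=C(CO)[C@H](O)C[C@](C)(CCC=C(C)C)[C@H]1/C=C/OC(=O)C=C(C)C | intermediate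
18 | neovibsanin I, (E)-2-[(1S,4R,6S,7R)-4-hydroxy-6-methyl-6-(4-methylpent-3-en-1-yl)-1-(2-oxopropyl)-1,3,4,5,6,7-hexahydro-2-benzofuran-7-yl]ethenyl 3-methylbut-2-enoate | CC(=O)C[C@@H]1OCC2=C1[C@H](/C=C/OC(=O)C=C(C)C)[C@@](C)(CCC=C(C)C)C[C@H]2O | target

**Step count**
Total steps: 10. Longest linear sequence: 10 steps (1 → 18).

**Steps most likely to fail, with fallbacks**

The radical cyclisation of step 8 carries the most risk. The methyl and homoprenyl groups on the prochiral C6 radical differ little in size, so the C6 selectivity may be modest. The iron hydride also has to choose the 1,1-disubstituted alkene over the trisubstituted one while an enal and a dienone are present. The fallback generates the same C6 radical by photoredox fragmentation instead of hydrogen-atom transfer to the polyene; it sets out from 10 and returns at 13. Mukaiyama hydration of the 1,1-disubstituted alkene of 10 (Co(acac)2, PhSiH3, O2, i-PrOH, rt; no acceptor arm is within reach at this stage) gives the tertiary alcohol F1. Heck coupling with 11 under the conditions of step 7 gives the hydroxy trienone-al F2. Acylation with chloro N-phthalimidoyl oxalate (Et3N, DMAP) gives the N-phthalimidoyl oxalate F3. Visible-light reduction (Ru(bpy)3(PF6)2, Hantzsch ester, i-Pr2NEt·HBF4, blue LEDs, 0 °C to rt) then releases the tertiary radical, which cyclises as in step 8 to 13. No metal hydride meets the enal, and the lower temperature should raise the diastereoselectivity.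

Step 3 may give low enantioselectivity with this new halide, and aldehyde 5 may isomerise or undergo a carbonyl-ene reaction. The fallback sets C4 by reagent-controlled ketone reduction instead of asymmetric C–C bond formation; it sets out from 5 and 6 and returns at 7. Ligand-free coupling (CrCl2 in excess, NiCl2 cat., DMF, rt) gives the racemic carbinol F4. Dess–Martin periodinane with NaHCO3 gives the ketone 3-bromo-4-(7-methyl-3-methylideneoct-6-enoyl)furan-2(5H)-one F5. Reduction with (S)-2-methyl-CBS-oxazaborolidine and catecholborane at −78 °C (bromobutenolide as the large group) gives (R)-7.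

In step 5 the free C3 hydroxyl of 9 may close onto the new enone before the silylene is in place. The fallback forms the dienone only after both hydroxyls are masked; it sets out from 7 and returns at 10. Lactone opening with MeNH(OMe)·HCl and AlMe3 (CH2Cl2, 0 °C) gives the hydroxy Weinreb amide F6. Treatment with t-Bu2Si(OTf)2 and 2,6-lutidine gives the silylene Weinreb amide F7. Reduction with i-Bu2AlH (THF, −78 °C) gives the silylene enal F8, and Wittig reaction with Ph3P=CHC(O)CH3 gives 10.

**Further compounds**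
F1 | step 8 | (3E,5Z)-5-bromo-5-[(4R)-2,2-di-tert-butyl-4-(2-hydroxy-2,6-dimethylhept-5-en-1-yl)-1,3,2-dioxasilinan-5-ylidene]pent-3-en-2-one | CC(=O)/C=C/C(Br)=C1\CO[Si](C(C)(C)C)(C(C)(C)C)O[C@@H]1CC(C)(O)CCC=C(C)C
F2 | step 8 | (2E,5E)-4-[(4R)-2,2-di-tert-butyl-4-(2-hydroxy-2,6-dimethylhept-5-en-1-yl)-1,3,2-dioxasilinan-5-ylidene]-7-oxoocta-2,5-dienal | CC(=O)/C=C/C(/C=C/C=O)=C1\CO[Si](C(C)(C)C)(C(C)(C)C)O[C@@H]1CC(C)(O)CCC=C(C)C
F3 | step 8 | N-phthalimidoyl oxalate of F2 (tertiary alkyl 1,3-dioxoisoindolin-2-yl oxalate) | CC(=O)/C=C/C(/C=C/C=O)=C1\CO[Si](C(C)(C)C)(C(C)(C)C)O[C@@H]1CC(C)(OC(=O)C(=O)ON2C(=O)c3ccccc3C2=O)CCC=C(C)C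
F4 | step 3 | racemic 3-bromo-4-(1-hydroxy-7-methyl-3-methylideneoct-6-en-1-yl)furan-2(5H)-one | O=C1OCC(=C1Br)C(O)CC(=C)CCC=C(C)C
F5 | step 3 | 3-bromo-4-(7-methyl-3-methylideneoct-6-enoyl)furan-2(5H)-one | O=C1OCC(=C1Br)C(=O)CC(=C)CCC=C(C)C
F6 | step 5 | (2Z,4R)-2-bromo-4-hydroxy-3-(hydroxymethyl)-N-methoxy-N,10-dimethyl-6-methylideneundeca-2,9-dienamide | CON(C)C(=O)/C(Br)=C(\CO)[C@H](O)CC(=C)CCC=C(C)C
F7 | step 5 | (2Z)-2-bromo-2-[(4R)-2,2-di-tert-butyl-4-(6-methyl-2-methylidenehept-5-en-1-yl)-1,3,2-dioxasilinan-5-ylidene]-N-methoxy-N-methylacetamide | CON(C)C(=O)/C(Br)=C1\CO[Si](C(C)(C)C)(C(C)(C)C)O[C@@H]1CC(=C)CCC=C(C)C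
F8 | step 5 | (2Z)-2-bromo-2-[(4R)-2,2-di-tert-butyl-4-(6-methyl-2-methylidenehept-5-en-1-yl)-1,3,2-dioxasilinan-5-ylidene]acetaldehyde | O=C/C(Br)=C1\CO[Si](C(C)(C)C)(C(C)(C)C)O[C@@H]1CC(=C)CCC=C(C)C
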